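The late time is where we must arrive: product at 15 min, in a flask whose readings stop at 6.00 min.

| setting | beta | flask |
|---|---|---|
| starting material | 1 M | 1.0 M |
| partner | 2 M | 2.00 M |
| free catalyst | 10 mM | 10 mM |
| remark | the very flask that is asked about, followed so far |  |
| time |  | 15 min |

beta run (percent of the starting material charged)

| time / min | product / % | starting material / % |
|---|---|---|
| 0.333 | 0 | 99.7 |
| 1.00 | 1.9 | 98.8 |
| 1.50 | 2.4 | 98.3 |
| 2.50 | 3.4 | 96.2 |
| 4.00 | 6.9 | 94.1 |
| 5.00 | 8.3 | 92.0 |
| 6.00 | 8.5 | 90.5 |

(readings scatter by 0.5 percentage points)

- amount of product in percent of the starting material charged, at 1.5 min, 5.0 min and 15 min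

The round that may be going on in this flask is this: partner and free catalyst give catalyst intermediate A, A gives catalyst intermediate B, B takes up starting material to give catalyst intermediate C, and C releases product and free catalyst. B can also fall to spent catalyst (deactivation).

We read the starting-material column row against row. From the first reading to the fourth it loses 0.0162 /min of the charge, and from the fourth to the last 0.0163 /min. No bend shows. The product column seems to pause, going from 8.3% to 8.5%, but that step of 0.2 percentage points stands beside a scatter of 0.5 points per reading.

So we carry one quantity, the drain w = 0.0162 /min, the fraction of the starting-material charge lost per minute between the first reading and the last. Product can trail that loss by what the catalyst holds as C, at most 1.00% of the charge. Our line w·t gives 2.44%, 8.12% and 24.3% at the asked times, with product up to that 1.00% lower.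

The forecast says 2%, 7.7% and 20%. At 15 min it sits 4.4 points below our line, on the ground that "The last product points hint at slowing".

The flask gives 2.27%, 8.02% and 22.5%, so the forecast held.

    catalyst intermediate A → catalyst intermediate B (k = 6.34 /min)
    catalyst intermediate B → spent catalyst (k = 0.0479 /min)
    catalyst intermediate C → free catalyst + product (k = 114 /min)
    starting material + catalyst intermediate B → catalyst intermediate C (k = 7.86 /M/min)
    partner + free catalyst → catalyst intermediate A (k = 1.80 /M/min)

Over 15 min product came at 0.0150 /min of the charge on average, against w of 0.0162 /min. At the charged starting material, the constant for the loss of B to spent catalyst, 0.0479 /min, is far smaller than the 7.86 /min at which B goes on in the round, by a factor of 164. By 15.0 min that loss has turned over 0.155% of the starting-material charge, and spent catalyst stands at 15.5% of the catalyst charged. At 150 min w·t reads 243% of the charge, while this flask holds product 78.4% and spent catalyst 93.3% of the catalyst charged.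

The numbers in the tables are simulated for an exercise; scatter was added.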